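## Retrosynthetic overview

1. Target ⇐ deacetylation/desilylation of the protected flavone ⇐ dehydrogenation of a 2-arylchroman-4-one (flavanone).
2. Key disconnection, C2–C1′: decarboxylative radical arylation joining 5,7-dihydroxy-4-oxochromane-2-carboxylic acid (rings A/C) to an aryl bromide that already carries the complete (7''S,8''S) arylglycerol ether.
3. Aryl bromide ⇐ chelation-controlled ArMgBr addition to an (S)-α-aryloxy aldehyde (sets 7''S) ⇐ Mitsunobu inversion of a methyl (R)-glycerate silyl ether with 4-bromo-2,6-dimethoxyphenol (sets 8''S).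
4. Chromanone acid ⇐ phloroglucinol + maleic anhydride; phloroglucinol ⇐ resorcinol bis-silyl ether by meta C–H borylation/oxidation; B-ring phenol ⇐ 4-bromophenol.
5. Ring order: ring B and the p-hydroxyphenyl ring are bought as 4-bromophenol units; the A-ring oxygenation is completed in step 7; ring C is closed in step 8 and aromatised to the pyranone in step 10.

Assumption: 4, 8 and 10 are taken as catalogue compounds (8 and 10 are silyl-protected 4-bromophenol and resorcinol).

## Route

**Step 1**
Reactants: 1, 4-bromophenol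
Product: 2, 4-bromo-2,6-diiodophenol
Conditions: I2 (2.1 equiv), 30% H2O2, H2O/MeOH, rt
Reagents that add atoms: iodine, II
Why: Electrophilic aromatic iodination of a phenol goes to both ortho positions because the para position is blocked by bromine.

**Step 2**
Reactants: 2, 4-bromo-2,6-diiodophenol
Product: 3, 4-bromo-2,6-dimethoxyphenol
Conditions: NaOMe (6 equiv), CuI (20 mol%), MeOH/DMF, 90 °C
Reagents that add atoms: sodium methoxide, C[O-].[Na+]
Why: Copper-catalysed Ullmann-type methoxylation replaces the two aryl iodides, which react much faster than the para aryl bromide, so the bromide survives.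

**Step 3**
Reactants: 4, methyl (2R)-2,3-dihydroxypropanoate (methyl D-glycerate)
Product: 5, methyl (2R)-2-hydroxy-3-[(triisopropylsilyl)oxy]propanoate
Conditions: TIPSCl (1.05 equiv), imidazole, CH2Cl2, 0 °C
Reagents that add atoms: triisopropylsilyl chloride, CC(C)[Si](Cl)(C(C)C)C(C)C
Why: The bulky silyl chloride silylates the primary hydroxyl selectively; the stereocentre is not touched.

**Step 4**
Reactants: 3, 4-bromo-2,6-dimethoxyphenol; 5, methyl (2R)-2-hydroxy-3-[(triisopropylsilyl)oxy]propanoate
Product: 6, methyl (2S)-2-(4-bromo-2,6-dimethoxyphenoxy)-3-[(triisopropylsilyl)oxy]propanoate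
Conditions: PPh3, DIAD, THF, 0 °C → rt
Reagents that add atoms: none
Why: Mitsunobu etherification of an activated α-hydroxy ester with the phenol proceeds by SN2 with clean inversion (2R → 2S), which sets C8''.

**Step 5**
Reactants: 6
Product: 7, (2S)-2-(4-bromo-2,6-dimethoxyphenoxy)-3-[(triisopropylsilyl)oxy]propanal
Conditions: DIBAL-H (1.1 equiv), CH2Cl2, −78 °C; Rochelle salt work-up; used crude
Reagents that add atoms: none
Why: Low-temperature DIBAL reduction of an α-alkoxy ester stops at the aldehyde via the stable aluminium hemiacetal, and the cold, non-basic conditions do not epimerise the α-centre.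

**Step 6**
Reactants: 7; 8, (4-bromophenoxy)triisopropylsilane
Product: 9, (1S,2S)-2-(4-bromo-2,6-dimethoxyphenoxy)-1-{4-[(triisopropylsilyl)oxy]phenyl}-3-[(triisopropylsilyl)oxy]propyl acetate
Conditions: 8, Mg, Et2O (→ ArMgBr); 7, MgBr2·OEt2, CH2Cl2, −78 °C; then Ac2O, DMAP, −78 → 0 °C
Reagents that add atoms: acetic anhydride, CC(=O)OC(C)=O
Why: Cram-chelate Grignard addition (Mg bridges C=O and the α-aryloxy oxygen, while the bulky β-OTIPS does not chelate) delivers the aryl group anti to CH2OTIPS to give the syn (threo) adduct, i.e. 7''S from 8''S, and the alkoxide is acetylated in the same pot.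

**Step 7**
Reactants: 10, 1,3-bis(trimethylsilyloxy)benzene
Product: 11, benzene-1,3,5-triol (phloroglucinol)
Conditions: [Ir(OMe)(cod)]2 (1.5 mol%), dtbpy (3 mol%), B2pin2, THF, 80 °C; then Oxone, acetone/H2O, rt
Reagents that add atoms: Oxone (potassium peroxymonosulfate), OOS(=O)(=O)[O-].[K+]
Why: Sterically controlled Ir-catalysed C–H borylation occurs only at C5 (the one position not ortho to a substituent), and one-pot oxidation of the boronate in aqueous acidic Oxone also hydrolyses the TMS ethers.

**Step 8**
Reactants: 11, phloroglucinol; 12, maleic anhydride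
Product: 13, (±)-5,7-dihydroxy-4-oxochromane-2-carboxylic acid
Conditions: BF3·OEt2, 1,4-dioxane, 80 °C; then sat. aq. NaHCO3, rt; HCl to pH 2
Reagents that add atoms: none
Why: Friedel–Crafts C-acylation of the electron-rich arene by the anhydride gives the β-aroylacrylic acid, and intramolecular oxa-Michael addition of the ortho phenol closes ring C (C2 is racemic, which does not matter).

**Step 9 (key step)**
Reactants: 9; 13 (1.5 equiv)
Product: 14, (1S,2S)-2-[4-(5,7-dihydroxy-4-oxochroman-2-yl)-2,6-dimethoxyphenoxy]-1-{4-[(triisopropylsilyl)oxy]phenyl}-3-[(triisopropylsilyl)oxy]propyl acetate (about 1:1 epimers at flavanone C2)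
Conditions: Ir[dF(CF3)ppy]2(dtbbpy)PF6 (2 mol%), NiCl2·glyme (10 mol%), dtbbpy (15 mol%), BTMG (1.5 equiv, i.e. 1 equiv per CO2H), DMF, blue LEDs, rt
Reagents that add atoms: none
Why: Proposed new method: the carboxylate of 13 is oxidised by excited Ir(III) and loses CO2 to give the secondary C2 α-aryloxy radical, which is captured by the ArNi(II)Br formed from 9 and reductively eliminates from Ni(III) to forge C2–C1′; the closest known reaction is the Ni/photoredox decarboxylative C(sp3)–C(sp2) arylation of cyclic α-oxy acids with aryl bromides, extended here to a 4-oxochromane acid with free phenols (one equivalent of base ionises only the CO2H), and because no radical is formed β to the side-chain aryl ether the 7''S,8''S centres are untouched while the new C2 centre is erased in step 10.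

**Step 10**
Reactants: 14
Product: 15, (1S,2S)-2-[4-(5,7-dihydroxy-4-oxo-4H-chromen-2-yl)-2,6-dimethoxyphenoxy]-1-{4-[(triisopropylsilyl)oxy]phenyl}-3-[(triisopropylsilyl)oxy]propyl acetate
Conditions: DDQ (2.5 equiv), 1,4-dioxane, 90 °C
Reagents that add atoms: none
Why: Classical DDQ dehydrogenation of a flavanone to a flavone (hydride abstraction from the O-substituted, B-ring-benzylic C2–H, then loss of H3); the C7'' acetate deactivates the only other electron-rich benzylic C–H.

**Step 11**
Reactants: 15
Product: 16, (−)-(7''S,8''S)-4'',5,7-trihydroxy-3',5'-dimethoxy-4',8''-oxyflavonolignan-7'',9''-diol (target)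
Conditions: K2CO3, MeOH, 0 °C → rt; then AcOH, TBAF, THF, rt
Reagents that add atoms: none
Why: Acetate methanolysis is done first, while the phenol is still silylated, so no p-quinone methide can form and scramble C7''; buffered fluoride then cleaves both TIPS ethers without affecting either stereocentre.

## Compound list

1 | 4-bromophenol | Oc1ccc(Br)cc1 | starting material
2 | 4-bromo-2,6-diiodophenol | Oc1c(I)cc(Br)cc1I | intermediate
3 | 4-bromo-2,6-dimethoxyphenol | COc1cc(Br)cc(OC)c1O | intermediate
4 | methyl (2R)-2,3-dihydroxypropanoate | COC(=O)[C@H](O)CO | starting material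
5 | methyl (2R)-2-hydroxy-3-[(triisopropylsilyl)oxy]propanoate | COC(=O)[C@H](O)CO[Si](C(C)C)(C(C)C)C(C)C | intermediate
6 | methyl (2S)-2-(4-bromo-2,6-dimethoxyphenoxy)-3-[(triisopropylsilyl)oxy]propanoate | COC(=O)[C@@H](Oc1c(OC)cc(Br)cc1OC)CO[Si](C(C)C)(C(C)C)C(C)C | intermediate
7 | (2S)-2-(4-bromo-2,6-dimethoxyphenoxy)-3-[(triisopropylsilyl)oxy]propanal | O=C[C@@H](Oc1c(OC)cc(Br)cc1OC)CO[Si](C(C)C)(C(C)C)C(C)C | intermediate
8 | (4-bromophenoxy)triisopropylsilane | CC(C)[Si](Oc1ccc(Br)cc1)(C(C)C)C(C)C | starting material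
9 | (1S,2S)-2-(4-bromo-2,6-dimethoxyphenoxy)-1-{4-[(triisopropylsilyl)oxy]phenyl}-3-[(triisopropylsilyl)oxy]propyl acetate | COc1cc(Br)cc(OC)c1O[C@@H](CO[Si](C(C)C)(C(C)C)C(C)C)[C@@H](OC(C)=O)c1ccc(O[Si](C(C)C)(C(C)C)C(C)C)cc1 | intermediate
10 | 1,3-bis(trimethylsilyloxy)benzene | C[Si](C)(C)Oc1cccc(O[Si](C)(C)C)c1 | starting material
11 | benzene-1,3,5-triol (phloroglucinol) | Oc1cc(O)cc(O)c1 | intermediate
12 | maleic anhydride | O=C1C=CC(=O)O1 | starting material
13 | (±)-5,7-dihydroxy-4-oxochromane-2-carboxylic acid | OC(=O)C1CC(=O)c2c(O)cc(O)cc2O1 | intermediate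
14 | (1S,2S)-2-[4-(5,7-dihydroxy-4-oxochroman-2-yl)-2,6-dimethoxyphenoxy]-1-{4-[(triisopropylsilyl)oxy]phenyl}-3-[(triisopropylsilyl)oxy]propyl acetate, C2 epimer mixture | COc1cc(C2CC(=O)c3c(O)cc(O)cc3O2)cc(OC)c1O[C@@H](CO[Si](C(C)C)(C(C)C)C(C)C)[C@@H](OC(C)=O)c1ccc(O[Si](C(C)C)(C(C)C)C(C)C)cc1 | intermediate
15 | (1S,2S)-2-[4-(5,7-dihydroxy-4-oxo-4H-chromen-2-yl)-2,6-dimethoxyphenoxy]-1-{4-[(triisopropylsilyl)oxy]phenyl}-3-[(triisopropylsilyl)oxy]propyl acetate | COc1cc(-c2cc(=O)c3c(O)cc(O)cc3o2)cc(OC)c1O[C@@H](CO[Si](C(C)C)(C(C)C)C(C)C)[C@@H](OC(C)=O)c1ccc(O[Si](C(C)C)(C(C)C)C(C)C)cc1 | intermediate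
16 | (−)-(7''S,8''S)-4'',5,7-trihydroxy-3',5'-dimethoxy-4',8''-oxyflavonolignan-7'',9''-diol | COc1cc(-c2cc(=O)c3c(O)cc(O)cc3o2)cc(OC)c1O[C@@H](CO)[C@@H](O)c1ccc(O)cc1 | target

## Summary

Total steps: 11.
Longest linear sequence: 8 steps (1 → 2 → 3 → 6 → 7 → 9 → 14 → 15 → 16; steps 1, 2, 4, 5, 6, 9, 10, 11).

Steps most likely to fail:

1. **Step 9** (decarboxylative arylation on an untested 4-oxochromane acid with free phenols; base-induced ring opening of 13 to the aroylacrylate could compete). Fallback: reverse the polarity and use two-electron chemistry — Miyaura borylation of 9, then Liebeskind–Srogl coupling with 5,7-dihydroxy-2-(methylthio)chromone, which gives flavone 15 directly.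
2. **Step 6** (chelation control may be weak because the aryl ether oxygen is a poor donor, eroding the threo:erythro ratio). Fallback: set both centres by auxiliary control — alkylate 3 with (R)-4-benzyl-3-(bromoacetyl)oxazolidin-2-one, run a Bu2BOTf Evans syn-glycolate aldol with 4-(triisopropylsilyloxy)benzaldehyde, and remove the auxiliary reductively with NaBH4.
3. **Step 10** (DDQ may be slow on the 5-hydroxyflavanone or may attack the electron-rich side chain). Fallback: dehydrogenate through a Pd enolate instead of by hydride abstraction — convert 14 to the C3–C4 silyl enol ether (TMSOTf, Et3N) and carry out a Saegusa–Ito oxidation (Pd(OAc)2, O2, DMSO).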